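The earlier runs and the new flask are calculated with made-up constants; the scatter is artificial.

The unit for free catalyst here is not the millimolar but the crossover charge, the charge at which the catalyst and the partner take equal shares of the substrate.

| flask | substrate | partner | free catalyst | remark | time |
|---|---|---|---|---|---|
| red | 1 M | 1 M | 10 mM | run made earlier |  |
| flask | 1.0 M | 1.00 M | 20 mM |  | 2.0 h |

- red (time / min: uncatalysed product / %, target / %): 4.00: 17.7, 4.9; 8.00: 26.9, 10.3; 12.0: 33.2, 13.7; 15.0: 35.6, 15.7; 20.0: 37.9, 19.3; 25.0: 39.1, 20.5

(readings scatter by 0.5 percentage points)

- ratio of uncatalysed product to target at 25 s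
- ratio of uncatalysed product to target at 8.0 min
- ratio of uncatalysed product to target at 2.0 h

- no earlier run changes the charge of free catalyst; that part of a forecast is a guess

The red run supplies this unit. Its uncatalysed product slows, and its last gain is about half of the gain before. Continuing that halving puts the plateau at 40.3%. I read this plateau as the partner's share of the substrate and the rest as the catalyst's. If the catalyst's pull scales with its charge, which is a guess, then the crossover charge is 6.75 mM. At a partner charge of 1.00 M, I take the plateau as the crossover charge over the sum of crossover and catalyst charges. The catalyst charge over the crossover charge is then the selectivity factor of the two routes.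

Now the ladder for this flask. The first red reading gives the partner route a time of 22.6 min. The plateau I reckon for the flask is 25.2%, and multiplying the two gives an estimated substrate lifetime of 5.70 min. At 25 s, far inside that lifetime, my nearest guide is the red ratio, which reads 3.61 and then 2.61 at its first two readings. I therefore expect the flask to stand above half of the first, 1.81. At 8.0 min, past one lifetime, half of the second gives about 1.31. At 2.0 h, long after that lifetime, I reckon the ratio as the crossover charge over the catalyst charge, 0.338, on the assumption that the catalyst's share reaches target intact.

The forecast says 1.9, 1.35 and 0.08, lower at the end than my 0.338, on the view that the uncatalysed product “behaves as a reversible adduct”.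

The flask gives 6.66, 0.854 and 0.636. At 2.00 h it holds 27.6% uncatalysed product against my 25.2%, with 43.5% target and 28.9% decomposed reagent.

    partner + catalyst intermediate → free catalyst + target (k = 1.26 M⁻¹ s⁻¹)
    substrate + partner → uncatalysed product (k = 0.00103 M⁻¹ s⁻¹)
    substrate + free catalyst → free catalyst + open intermediate (k = 0.0901 M⁻¹ s⁻¹)
    open intermediate → decomposed reagent (k = 0.00311 s⁻¹)
    free catalyst + open intermediate ⇌ catalyst intermediate (K = 0.450 M⁻¹, k = 1.18 M⁻¹ s⁻¹)

For the further flask with 0.0050 M of free catalyst, the crossover charge of 6.75 mM gives a plateau of 57.4%, and that flask holds 58.1% uncatalysed product at 2.00 h.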